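**Plan**
- Retrosynthesis: remove the five O-benzyl groups, then cut the tetrahydrofuran ring of the cis-fused furo[3,4-c]furan-1-one at C3a–C4 and C6–C6a in one retro-[3+2] step.
- Enabling feature: the C4H2–O5–C6H(aryl) segment of the tetrahydrofuran ring is a latent carbonyl ylide, and the ring-fusion carbons C3a/C6a are the β/α carbons of the γ-lactone, i.e. the C=C of a 5-aryl butenolide.
- Forward: the lactone ring comes first (Stetter keto ester, asymmetric transfer hydrogenation, lactonisation) and is dehydrogenated to the (S)-butenolide by selenoxide elimination.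
- The ylide precursor, an α-chloro silylmethyl ether, is made in two steps from 3,4-bis(benzyloxy)benzaldehyde; the cycloaddition closes the tetrahydrofuran ring and hydrogenolysis frees the phenols.
- Stereochemistry: C3 from the catalyst-controlled ketone reduction; C3a, C6a and C6 from the cycloaddition (attack anti to the C5 aryl group, cis alkene, exo transition state).

Key step: step 7

Assumption: both benzyl-protected aldehydes and (trimethylsilyl)methanol are taken as purchasable; each aldehyde is otherwise one O-benzylation from the parent hydroxybenzaldehyde.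

**Step 1**
Reactants: 1 3,4,5-tris(benzyloxy)benzaldehyde; 2 methyl acrylate
Product: 3 methyl 4-oxo-4-[3,4,5-tris(benzyloxy)phenyl]butanoate
Conditions: 3-benzyl-5-(2-hydroxyethyl)-4-methylthiazolium chloride (20 mol%), Et3N, DMF, 70 °C
Reagents that add atoms: none
Why: Stetter reaction, in which the thiazolium-derived carbene turns the aldehyde into an acyl-anion equivalent that adds 1,4 to the acrylate, while the competing benzoin addition is reversible and drains into the keto ester.

**Step 2**
Reactants: 3 methyl 4-oxo-4-[3,4,5-tris(benzyloxy)phenyl]butanoate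
Product: 5 (5S)-5-[3,4,5-tris(benzyloxy)phenyl]dihydrofuran-2(3H)-one, via hydroxy ester 4 (not isolated)
Conditions: RuCl[(S,S)-TsDPEN](p-cymene) (1 mol%), HCO2H/Et3N (5:2), DMF, 40 °C; then PPTS (cat.), toluene, 60 °C
Reagents that add atoms: none
Why: Noyori asymmetric transfer hydrogenation of an aryl alkyl ketone, where the (S,S)-TsDPEN ruthenium hydride should give the S carbinol in the same sense as for acetophenone, followed by lactonisation through acyl substitution, which does not touch the new C–O stereocenter.

**Step 3**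
Reactants: 5 (5S)-5-[3,4,5-tris(benzyloxy)phenyl]dihydrofuran-2(3H)-one
Product: 7 (5S)-3-(phenylselanyl)-5-[3,4,5-tris(benzyloxy)phenyl]dihydrofuran-2(3H)-one (both C3 epimers), via lithium enolate 6 (not isolated)
Conditions: LiN(iPr)2, THF, −78 °C; then PhSeCl, −78 °C
Reagents that add atoms: phenylselenenyl chloride, Cl[Se]c1ccccc1
Why: α-selenenylation of a lactone lithium enolate, where only C3 is deprotonated and the C3 epimer mixture is irrelevant because that carbon becomes sp2 in the next step.

**Step 4**
Reactants: 7 (5S)-3-(phenylselanyl)-5-[3,4,5-tris(benzyloxy)phenyl]dihydrofuran-2(3H)-one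
Product: 9 (5S)-5-[3,4,5-tris(benzyloxy)phenyl]furan-2(5H)-one, via selenoxide 8 (not isolated)
Conditions: H2O2 (30% aq.), CH2Cl2, 0 °C → rt, no amine base
Reagents that add atoms: none
Why: selenide oxidation and selenoxide syn-elimination, in which the only syn β-hydrogens are on C4, so the endocyclic α,β-unsaturated lactone should form under neutral conditions that spare the base-labile C5–H stereocenter.

**Step 5**
Reactants: 10 3,4-bis(benzyloxy)benzaldehyde; 11 (trimethylsilyl)methanol
Product: 12 3,4-bis(benzyloxy)benzaldehyde bis[(trimethylsilyl)methyl] acetal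
Conditions: 11 (2.5 equiv in all), PPTS (cat.), cyclohexane, reflux, Dean–Stark trap; Et3N quench
Reagents that add atoms: (trimethylsilyl)methanol (the second equivalent of 11), C[Si](C)(C)CO
Why: acid-catalysed acetalisation driven by azeotropic removal of water, in which two equivalents of the primary silylmethyl alcohol, stable to mild acid, add to the aldehyde carbon through the hemiacetal and the aryl-stabilised oxocarbenium ion.

**Step 6**
Reactants: 12 3,4-bis(benzyloxy)benzaldehyde bis[(trimethylsilyl)methyl] acetal
Product: 13 [3,4-bis(benzyloxy)phenyl](chloro)methyl (trimethylsilyl)methyl ether (racemic, used crude at once)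
Conditions: AcCl, SOCl2 (cat.), CH2Cl2, 0 °C → rt; volatiles removed under vacuum
Reagents that add atoms: acetyl chloride, CC(=O)Cl
Why: acetal to α-chloro ether exchange with an acyl chloride, where acylation of one acetal oxygen and loss of the ester give the aryl-stabilised oxocarbenium chloride that collapses to the α-chloro ether.

**Step 7**
Reactants: 9 (5S)-5-[3,4,5-tris(benzyloxy)phenyl]furan-2(5H)-one; 13 [3,4-bis(benzyloxy)phenyl](chloro)methyl (trimethylsilyl)methyl ether
Product: 15 (3S,3aR,6S,6aS)-6-[3,4-bis(benzyloxy)phenyl]-3-[3,4,5-tris(benzyloxy)phenyl]tetrahydro-1H,3H-furo[3,4-c]furan-1-one, via carbonyl ylide 14 (not isolated)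
Conditions: 13 (3 equiv), CsF (2.5 equiv, flame-dried), MeCN, 0 °C → rt
Reagents that add atoms: none
Why: Fluoride attacks silicon of 13 as chloride leaves the benzylic carbon (silicon-based 1,3-elimination through the aryl-stabilised oxocarbenium ion), releasing the nonstabilised carbonyl ylide 14, a 4π-electron 1,3-dipole that adds suprafacially across C3=C4 of butenolide 9 in a concerted, asynchronous [3+2] cycloaddition. The closest known reaction type is the fluoride-induced generation of nonstabilised carbonyl ylides from α-chloroalkyl silylmethyl ethers and their cycloaddition to α,β-unsaturated esters, together with carbonyl ylide–butenolide cycloadditions used for furofuranone lignan skeletons. The tetrahydrofuran ring closes by the [3+2] cycloaddition itself, both C–C bonds in one event, so the cis ring fusion at C3a/C6a follows from the cis endocyclic alkene. The absolute configuration at C3a and C6a should come from attack on the face of 9 anti to the C5 aryl group, and C6 from the exo transition state of the W-shaped ylide, in which its aryl group and oxygen point away from the lactone ring. The step needs regioselectivity (CH2 terminus to the β-carbon), which the electron-rich aryl group should secure by placing cationic character on the benzylic terminus and leaving the small CH2 terminus as the nucleophilic end for the electrophilic, more hindered β-carbon; it also needs 9 to keep its configuration, which is served by keeping 13 in excess over fluoride so that fluoride is consumed at silicon and not as a base toward the acidic C5–H.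

**Step 8**
Reactants: 15 (3S,3aR,6S,6aS)-6-[3,4-bis(benzyloxy)phenyl]-3-[3,4,5-tris(benzyloxy)phenyl]tetrahydro-1H,3H-furo[3,4-c]furan-1-one
Product: 16 (3S,3aR,6S,6aS)-6-(3,4-dihydroxyphenyl)-3-(3,4,5-trihydroxyphenyl)tetrahydro-1H,3H-furo[3,4-c]furan-1-one
Conditions: H2 (1 atm), Pd/C (10%), EtOAc/MeOH, rt, stopped after uptake of five equivalents; filtration and isolation under argon
Reagents that add atoms: none
Why: catalytic hydrogenolysis of aryl benzyl ethers, which should be cleaved faster over Pd/C at 1 atm without acid than the secondary benzylic C–O bonds of the lactone and the tetrahydrofuran, and which touches no stereocenter.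

**Compound list**
1 | 3,4,5-tris(benzyloxy)benzaldehyde | O=Cc1cc(OCc2ccccc2)c(OCc2ccccc2)c(OCc2ccccc2)c1 | starting material
2 | methyl acrylate | COC(=O)C=C | starting material
3 | methyl 4-oxo-4-[3,4,5-tris(benzyloxy)phenyl]butanoate | COC(=O)CCC(=O)c1cc(OCc2ccccc2)c(OCc2ccccc2)c(OCc2ccccc2)c1 | intermediate
4 | methyl (4S)-4-hydroxy-4-[3,4,5-tris(benzyloxy)phenyl]butanoate | COC(=O)CC[C@H](O)c1cc(OCc2ccccc2)c(OCc2ccccc2)c(OCc2ccccc2)c1 | intermediate
5 | (5S)-5-[3,4,5-tris(benzyloxy)phenyl]dihydrofuran-2(3H)-one | O=C1O[C@H](c2cc(OCc3ccccc3)c(OCc3ccccc3)c(OCc3ccccc3)c2)CC1 | intermediate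
6 | lithium (5S)-5-[3,4,5-tris(benzyloxy)phenyl]-4,5-dihydrofuran-2-olate | [Li]OC1=CC[C@@H](c2cc(OCc3ccccc3)c(OCc3ccccc3)c(OCc3ccccc3)c2)O1 | intermediate
7 | (5S)-3-(phenylselanyl)-5-[3,4,5-tris(benzyloxy)phenyl]dihydrofuran-2(3H)-one, both C3 epimers | O=C1O[C@H](c2cc(OCc3ccccc3)c(OCc3ccccc3)c(OCc3ccccc3)c2)CC1[Se]c1ccccc1 | intermediate
8 | (5S)-3-(phenylseleninyl)-5-[3,4,5-tris(benzyloxy)phenyl]dihydrofuran-2(3H)-one | O=C1O[C@H](c2cc(OCc3ccccc3)c(OCc3ccccc3)c(OCc3ccccc3)c2)CC1[Se](=O)c1ccccc1 | intermediate
9 | (5S)-5-[3,4,5-tris(benzyloxy)phenyl]furan-2(5H)-one | O=C1O[C@H](c2cc(OCc3ccccc3)c(OCc3ccccc3)c(OCc3ccccc3)c2)C=C1 | intermediate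
10 | 3,4-bis(benzyloxy)benzaldehyde | O=Cc1ccc(OCc2ccccc2)c(OCc2ccccc2)c1 | starting material
11 | (trimethylsilyl)methanol | C[Si](C)(C)CO | starting material
12 | 3,4-bis(benzyloxy)benzaldehyde bis[(trimethylsilyl)methyl] acetal | C[Si](C)(C)COC(OC[Si](C)(C)C)c1ccc(OCc2ccccc2)c(OCc2ccccc2)c1 | intermediate
13 | [3,4-bis(benzyloxy)phenyl](chloro)methyl (trimethylsilyl)methyl ether, racemic | C[Si](C)(C)COC(Cl)c1ccc(OCc2ccccc2)c(OCc2ccccc2)c1 | intermediate
14 | carbonyl ylide, [3,4-bis(benzyloxy)benzylidene]oxonium methylide | [CH2-][O+]=Cc1ccc(OCc2ccccc2)c(OCc2ccccc2)c1 | intermediate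
15 | (3S,3aR,6S,6aS)-6-[3,4-bis(benzyloxy)phenyl]-3-[3,4,5-tris(benzyloxy)phenyl]tetrahydro-1H,3H-furo[3,4-c]furan-1-one | O=C1O[C@H](c2cc(OCc3ccccc3)c(OCc3ccccc3)c(OCc3ccccc3)c2)[C@H]2CO[C@H](c3ccc(OCc4ccccc4)c(OCc4ccccc4)c3)[C@@H]12 | intermediate
16 | (3S,3aR,6S,6aS)-6-(3,4-dihydroxyphenyl)-3-(3,4,5-trihydroxyphenyl)tetrahydro-1H,3H-furo[3,4-c]furan-1-one | O=C1O[C@H](c2cc(O)c(O)c(O)c2)[C@H]2CO[C@H](c3ccc(O)c(O)c3)[C@@H]12 | target

**Totals**
Total step count: 8. Longest linear sequence: 6 steps (steps 1, 2, 3, 4, 7, 8); the ylide precursor branch (steps 5, 6) joins at step 7.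

**Steps most likely to fail**

Step 7. Fluoride may act as a base toward the acidic C5–H of the butenolide, causing loss of configuration or migration of the double bond out of conjugation. The cycloaddition may also show incomplete exo or regiochemical control, and the ylide may collapse or dimerise before it is trapped. The fallback sets out from 9 and comes back at 15, making the same two bonds stepwise under non-equilibrating conditions. Benzophenone-sensitised irradiation of 9 in methanol (350 nm) should add a hydroxymethyl radical to C4 anti to the C5 aryl group and give (4R,5S)-4-(hydroxymethyl)-5-[3,4,5-tris(benzyloxy)phenyl]dihydrofuran-2(3H)-one F1. Separately, aldehyde 10 is converted with HC(OMe)3 and catalytic TsOH in MeOH into 3,4-bis(benzyloxy)benzaldehyde dimethyl acetal F2. Acetal exchange of F1 with excess F2 (PPTS, toluene, removal of methanol) then gives the mixed methyl acetal F3. LiN(iPr)2 and Me3SiCl in THF at −78 °C convert it into the silyl ketene acetal F4. Me3SiOTf in CH2Cl2 at −78 °C should ionise the acetal to the oxocarbenium ion and close the C6–C6a bond (intramolecular Mukaiyama-type acetal aldol reaction); the five-membered ring enforces cis fusion, and 15 results.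

Step 8. Hydrogenolysis may run on from the aryl benzyl ethers to the benzylic C–O bonds of the lactone or the tetrahydrofuran, and the freed pyrogallol may oxidise in air. The fallback sets out from 15 and comes back at 16. BCl3 with pentamethylbenzene as cation scavenger in CH2Cl2 at −78 °C, quenched with methanol, cleaves the aryl benzyl ethers by a non-reductive Lewis-acid path; it makes no new compound (none F0).

Step 2. Hydride transfer to the electron-rich, 3,5-disubstituted aryl ketone may discriminate the two faces poorly, or the benzylic carbinol may ionise under acid during lactonisation and erode the configuration. The fallback sets out from 1 and comes back at 9, bypassing steps 1 to 4. CH2=CHMgBr in THF at 0 °C adds to 1 and gives racemic 1-[3,4,5-tris(benzyloxy)phenyl]prop-2-en-1-ol F5. Kinetic resolution with immobilised Candida antarctica lipase B and vinyl acetate should leave (S)-1-[3,4,5-tris(benzyloxy)phenyl]prop-2-en-1-ol F6 and acetylate the other enantiomer to (R)-1-[3,4,5-tris(benzyloxy)phenyl]prop-2-en-1-yl acetate F7, which is separated. Acryloyl chloride and iPr2NEt in CH2Cl2 at 0 °C convert the remaining alcohol into (S)-1-[3,4,5-tris(benzyloxy)phenyl]prop-2-en-1-yl acrylate F8. Ring-closing metathesis of this diene with the second-generation Grubbs catalyst in CH2Cl2 at reflux closes butenolide 9 under neutral conditions.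

**Further compounds**
F1 | step 7 | (4R,5S)-4-(hydroxymethyl)-5-[3,4,5-tris(benzyloxy)phenyl]dihydrofuran-2(3H)-one | O=C1O[C@H](c2cc(OCc3ccccc3)c(OCc3ccccc3)c(OCc3ccccc3)c2)[C@@H](CO)C1
F2 | step 7 | 3,4-bis(benzyloxy)benzaldehyde dimethyl acetal | COC(OC)c1ccc(OCc2ccccc2)c(OCc2ccccc2)c1
F3 | step 7 | (4R,5S)-4-({[3,4-bis(benzyloxy)phenyl](methoxy)methoxy}methyl)-5-[3,4,5-tris(benzyloxy)phenyl]dihydrofuran-2(3H)-one, mixed methyl acetal, both acetal epimers | O=C1O[C@H](c2cc(OCc3ccccc3)c(OCc3ccccc3)c(OCc3ccccc3)c2)[C@@H](COC(OC)c2ccc(OCc3ccccc3)c(OCc3ccccc3)c2)C1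
F4 | step 7 | silyl ketene acetal, (4R,5S)-4-({[3,4-bis(benzyloxy)phenyl](methoxy)methoxy}methyl)-5-[3,4,5-tris(benzyloxy)phenyl]-2-(trimethylsilyloxy)-4,5-dihydrofuran | C[Si](C)(C)OC1=C[C@H](COC(OC)c2ccc(OCc3ccccc3)c(OCc3ccccc3)c2)[C@@H](c2cc(OCc3ccccc3)c(OCc3ccccc3)c(OCc3ccccc3)c2)O1
F5 | step 2 | racemic 1-[3,4,5-tris(benzyloxy)phenyl]prop-2-en-1-ol | C=CC(O)c1cc(OCc2ccccc2)c(OCc2ccccc2)c(OCc2ccccc2)c1
F6 | step 2 | (S)-1-[3,4,5-tris(benzyloxy)phenyl]prop-2-en-1-ol | C=C[C@H](O)c1cc(OCc2ccccc2)c(OCc2ccccc2)c(OCc2ccccc2)c1
F7 | step 2 | (R)-1-[3,4,5-tris(benzyloxy)phenyl]prop-2-en-1-yl acetate | C=C[C@@H](OC(C)=O)c1cc(OCc2ccccc2)c(OCc2ccccc2)c(OCc2ccccc2)c1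
F8 | step 2 | (S)-1-[3,4,5-tris(benzyloxy)phenyl]prop-2-en-1-yl acrylate | C=CC(=O)O[C@H](c1cc(OCc2ccccc2)c(OCc2ccccc2)c(OCc2ccccc2)c1)C=C
F0 | step 8 | none | none
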